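**Plan**

- Numbering: chroman O1, C2–C8a; side chain C1'–C12' counted from C2 (ketone C9', methyl centre C8').
- Cuts, in retrosynthetic order: C9'=O back to the carbinol; C4'–C5' (sp2–sp3), which splits the target into the chroman half as an (E)-C4' vinyl iodide and the C5'–C12' half as a C5'=C6' terminal alkene; then C2'–C3', O1–C2 and C4–C4a in the chroman half, and C10'–C11', C9'–C10' and C7'–C8' in the other half.
- Enabling feature: the C3'=C4' trisubstituted (E)-alkene, whose methyl-bearing C4' is bonded to the unbranched C5'H2–C6'H2–C7'H2 run. C4' can therefore be an sp2 iodide and C5' the boron-bearing end of a hydroborated vinyl group.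
- Forward order: the dihydropyran ring (O1–C2–C3–C4–C4a–C8a) is closed on the bought arene by Pd-catalysed asymmetric O-allylation; the C2 vinyl group is grown into the (E)-iodoalkene; the two halves are joined at C4'–C5'; oxidation at C9' and desilylation finish.
- Stereochemistry: C2 (R) from the chiral Pd ligand; C8' (S) from the oxazolidinone auxiliary; C3'=C4' (E) from syn hydrozirconation of a 2-alkyne, kept by the stereoretentive coupling; C9' is carried as an epimer mixture and erased by oxidation.

Key step: step 16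

Remark: the enantiomer of the ligand in step 6 is chosen to give the (2S)-vinylchroman 9 from the (E)-carbonate 8.

**Route**

Step 1
Reactants: 1 2-methylhydroquinone
Product: 2 2-methyl-4-(triisopropylsilyloxy)phenol
Conditions: TIPSCl (1.0 equiv), imidazole, DMF, 0 °C
Reagents that add atoms: chlorotriisopropylsilane, CC(C)[Si](Cl)(C(C)C)C(C)C
Why: Silyl ether formation; the hydroxyl meta to the methyl group is the less hindered and slightly more acidic one, so the bulky silyl chloride should take it selectively.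

Step 2
Reactants: 2 2-methyl-4-(triisopropylsilyloxy)phenol
Product: 3 2-iodo-6-methyl-4-(triisopropylsilyloxy)phenol
Conditions: NIS (1.05 equiv), TsOH·H2O (10 mol %), CH2Cl2, 0 °C, dark
Reagents that add atoms: N-iodosuccinimide, O=C1CCC(=O)N1I
Why: Electrophilic aromatic iodination directed by the free hydroxyl; the para position and one ortho position are blocked, so only the remaining ortho carbon is open.

Step 3
Reactants: 4 (E)-3-methylpent-2-en-4-yn-1-ol
Product: 5 (E)-3-methylpenta-2,4-dien-1-ol
Conditions: H2 (1 atm), Lindlar catalyst, quinoline, EtOAc, 0 °C, stopped after 1 equiv H2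
Reagents that add atoms: none
Why: Lindlar semi-hydrogenation of the terminal alkyne of a conjugated enyne stops at the diene and leaves the (E)-trisubstituted alkene untouched.

Step 4
Reactants: 5 (E)-3-methylpenta-2,4-dien-1-ol; 3 2-iodo-6-methyl-4-(triisopropylsilyloxy)phenol
Product: 7 2-[(3E)-5-hydroxy-3-methylpent-3-en-1-yl]-6-methyl-4-(triisopropylsilyloxy)phenol, via bis(9-BBN) adduct 6 (not isolated)
Conditions: 9-BBN dimer (1.1 equiv), THF, 0 °C to rt; then 3 M aq K3PO4, 3, PdCl2(dppf)·CH2Cl2 (5 mol %), DMF, 50 °C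
Reagents that add atoms: none
Why: B-alkyl Suzuki–Miyaura coupling; 9-BBN adds only to the monosubstituted terminus of the 1,3-diene (the hydroxyl is held as its borinate and released by the aqueous base before the catalyst is added), so the aryl–CH2 bond forms with the (E)-allylic alcohol unit intact.

Step 5
Reactants: 7 2-[(3E)-5-hydroxy-3-methylpent-3-en-1-yl]-6-methyl-4-(triisopropylsilyloxy)phenol
Product: 8 (2E)-5-[2-hydroxy-3-methyl-5-(triisopropylsilyloxy)phenyl]-3-methylpent-2-en-1-yl methyl carbonate
Conditions: ClCO2Me (1.1 equiv), pyridine, CH2Cl2, −20 to 0 °C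
Reagents that add atoms: methyl chloroformate, COC(=O)Cl
Why: Chemoselective O-acylation; under non-ionising conditions the primary allylic alcohol should react well ahead of the 2,6-disubstituted phenol.

Step 6
Reactants: 8 (2E)-5-[2-hydroxy-3-methyl-5-(triisopropylsilyloxy)phenyl]-3-methylpent-2-en-1-yl methyl carbonate
Product: 9 (2S)-2-ethenyl-2,8-dimethyl-6-(triisopropylsilyloxy)chroman
Conditions: Pd2(dba)3·CHCl3 (2 mol %), N,N'-(trans-cyclohexane-1,2-diyl)bis[2-(diphenylphosphino)benzamide] (6 mol %, the enantiomer that gives the (2S)-vinylchroman), AcOH (1 equiv), CH2Cl2, rt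
Reagents that add atoms: none
Why: Intramolecular Pd-catalysed asymmetric allylic alkylation (Tsuji–Trost type) of a phenol; ionisation gives a π-allyl complex, the phenol attacks its fully substituted terminus to close the six-membered ring instead of an eight-membered one, and the chiral diphosphine pocket selects the face, setting C2.

Step 7
Reactants: 9 (2S)-2-ethenyl-2,8-dimethyl-6-(triisopropylsilyloxy)chroman
Product: 11 2-[(2S)-2,8-dimethyl-6-(triisopropylsilyloxy)chroman-2-yl]ethanol, via alkylborane 10 (not isolated)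
Conditions: 9-BBN (1.5 equiv), THF, rt to 40 °C; then 30% H2O2, 3 M aq NaOAc, 0 °C to rt
Reagents that add atoms: hydrogen peroxide, OO
Why: Anti-Markovnikov hydroboration–oxidation of the vinyl group; boron goes to the terminal carbon, away from the quaternary C2, and the acetate-buffered oxidation spares the aryl silyl ether.

Step 8
Reactants: 11 2-[(2S)-2,8-dimethyl-6-(triisopropylsilyloxy)chroman-2-yl]ethanol
Product: 12 (2S)-2-(2-iodoethyl)-2,8-dimethyl-6-(triisopropylsilyloxy)chroman
Conditions: I2, PPh3, imidazole, CH2Cl2, 0 °C to rt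
Reagents that add atoms: iodine, II
Why: Appel-type iodination of a primary alcohol by SN2 displacement of the alkoxyphosphonium ion.

Step 9
Reactants: 12 (2S)-2-(2-iodoethyl)-2,8-dimethyl-6-(triisopropylsilyloxy)chroman
Product: 13 (2R)-2,8-dimethyl-2-(pent-3-yn-1-yl)-6-(triisopropylsilyloxy)chroman
Conditions: 1-propynyllithium (2 equiv), THF/DMPU, 0 °C to rt
Reagents that add atoms: 1-propynyllithium, [Li]C#CC
Why: SN2 alkylation of a lithium acetylide by a primary iodide in a dipolar cosolvent; the reacting carbon is one CH2 removed from the quaternary centre, so substitution should outrun elimination.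

Step 10
Reactants: 13 (2R)-2,8-dimethyl-2-(pent-3-yn-1-yl)-6-(triisopropylsilyloxy)chroman
Product: 15 (2R)-2-[(3E)-4-iodopent-3-en-1-yl]-2,8-dimethyl-6-(triisopropylsilyloxy)chroman, via alkenylzirconocene 14 (not isolated)
Conditions: Cp2Zr(H)Cl (2.5 equiv), THF, 50 °C, dark; then I2, THF, 0 °C
Reagents that add atoms: iodine, II
Why: Hydrozirconation–iodination; syn addition of Zr–H with excess reagent and warming equilibrates zirconium onto the methyl-bearing alkyne carbon, and iodinolysis with retention gives the (E)-2-iodo-2-alkene.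

Step 11
Reactants: 16 (4R)-4-benzyl-3-propanoyl-1,3-oxazolidin-2-one
Product: 18 (4R)-4-benzyl-3-[(2S)-2-methylpent-4-enoyl]-1,3-oxazolidin-2-one, via sodium enolate 17 (not isolated)
Conditions: NaHMDS (1.1 equiv), THF, −78 °C; allyl iodide (3 equiv), −78 to −45 °C
Reagents that add atoms: allyl iodide, C=CCI
Why: Evans auxiliary alkylation; the chelated (Z)-enolate is attacked on the face opposite the benzyl group, which sets the (S)-methyl centre (C8' of the target).

Step 12
Reactants: 18 (4R)-4-benzyl-3-[(2S)-2-methylpent-4-enoyl]-1,3-oxazolidin-2-one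
Product: 19 (2S)-2-methylpent-4-en-1-ol
Conditions: LiBH4, Et2O, MeOH (1 equiv), 0 °C
Reagents that add atoms: none
Why: Reductive removal of the auxiliary with lithium borohydride; the exocyclic imide carbonyl is reduced to the primary alcohol without touching the stereocentre.

Step 13
Reactants: 19 (2S)-2-methylpent-4-en-1-ol
Product: 20 (2S)-2-methylpent-4-enal
Conditions: Dess–Martin periodinane, NaHCO3, CH2Cl2, 0 °C; silica plug, solution concentrated cold and used at once
Reagents that add atoms: none
Why: Buffered Dess–Martin oxidation is non-basic, so the enolisable α-methyl aldehyde should form without racemisation; it is not stored because it is volatile.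

Step 14
Reactants: 20 (2S)-2-methylpent-4-enal
Product: 21 2-[(2S)-pent-4-en-2-yl]oxirane (both epimers at the oxirane carbon)
Conditions: Me3S+ I−, n-BuLi, THF, −10 °C; then 20, −10 to 0 °C
Reagents that add atoms: trimethylsulfonium iodide, C[S+](C)C.[I-]
Why: Corey–Chaykovsky epoxidation; methylene transfer from the sulfonium ylide to the aldehyde is fast at low temperature, and the new oxirane centre needs no control because it becomes the ketone carbon.

Step 15
Reactants: 21 2-[(2S)-pent-4-en-2-yl]oxirane
Product: 22 (4S)-4,8-dimethylnona-1,7-dien-5-ol (both C5 epimers)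
Conditions: Me2C=CHMgBr (1.5 equiv), CuI (10 mol %), THF, −30 to 0 °C; aq NH4Cl
Reagents that add atoms: 2-methyl-1-propenylmagnesium bromide, CC(C)=C[Mg]Br
Why: Copper-catalysed Grignard opening of a terminal epoxide at its CH2 carbon; using the alkenyl nucleophile gives the linear prenyl carbinol directly and avoids the allylic transposition of prenyl–metal additions to carbonyls.

Step 16
Reactants: 22 (4S)-4,8-dimethylnona-1,7-dien-5-ol; 15 (2R)-2-[(3E)-4-iodopent-3-en-1-yl]-2,8-dimethyl-6-(triisopropylsilyloxy)chroman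
Product: 24 (2R)-2-[(3E,8S)-9-hydroxy-4,8,12-trimethyltrideca-3,11-dien-1-yl]-2,8-dimethyl-6-(triisopropylsilyloxy)chroman (both C9' epimers), via alkylborane 23 (not isolated)
Conditions: 9-BBN dimer (1.5 equiv), THF, rt; then 3 M aq K3PO4, 15, PdCl2(dppf)·CH2Cl2 (5 mol %), AsPh3 (5 mol %), DMF, rt, dark
Reagents that add atoms: none
Why: B-alkyl Suzuki–Miyaura coupling: 9-BBN adds anti-Markovnikov to the monosubstituted C5'=C6' alkene of 22 (the free hydroxyl is carried as its O-borinate), hydroxide converts the primary alkylborane into the borate, Pd(0) inserts into the C4'–I bond of 15, and transmetalation followed by reductive elimination forges the C4'(sp2)–C5'(sp3) bond. The closest known reaction type is the alkyl-9-BBN/(E)-2-iodo-2-alkene fragment coupling used to make trisubstituted (E)-olefins in polyketide and terpenoid work. The step closes no ring and creates no stereocentre, but it must leave intact the E geometry at C3'=C4', the C8' methyl centre and the C11'=C12' alkene. Geometry is secured because oxidative addition and reductive elimination are stereoretentive at sp2 carbon; C8' cannot epimerise because C9' is still at the alcohol oxidation level; chemoselectivity rests on the large rate difference of 9-BBN between a terminal vinyl group and the trisubstituted 2-methylpropenyl unit. The dppf/AsPh3 catalyst system speeds transmetalation and reductive elimination so that β-hydride elimination of the alkylpalladium should not compete.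

Step 17
Reactants: 24 (2R)-2-[(3E,8S)-9-hydroxy-4,8,12-trimethyltrideca-3,11-dien-1-yl]-2,8-dimethyl-6-(triisopropylsilyloxy)chroman
Product: 25 (2R)-2,8-dimethyl-2-[(3E,8S)-4,8,12-trimethyl-9-oxotrideca-3,11-dien-1-yl]-6-(triisopropylsilyloxy)chroman
Conditions: Dess–Martin periodinane, NaHCO3, CH2Cl2, 0 °C
Reagents that add atoms: none
Why: Buffered Dess–Martin oxidation converts both carbinol epimers to the one ketone without moving the β,γ-alkene into conjugation or epimerising C8', while the silyl ether shields the oxidation-prone chromanol.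

Step 18
Reactants: 25 (2R)-2,8-dimethyl-2-[(3E,8S)-4,8,12-trimethyl-9-oxotrideca-3,11-dien-1-yl]-6-(triisopropylsilyloxy)chroman
Product: 26 (2R)-2,8-dimethyl-2-[(3E,8S)-4,8,12-trimethyl-9-oxotrideca-3,11-dien-1-yl]chroman-6-ol
Conditions: TBAF, AcOH (1:1.2), THF, 0 °C, under argon
Reagents that add atoms: none
Why: Fluoride cleavage of the aryl silyl ether; buffering with acetic acid keeps the medium near neutral, so the epimerisable, deconjugated ketone should survive.

**Compound list**

1 | 2-methylhydroquinone | Cc1cc(O)ccc1O | starting material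
2 | 2-methyl-4-(triisopropylsilyloxy)phenol | Cc1cc(O[Si](C(C)C)(C(C)C)C(C)C)ccc1O | intermediate
3 | 2-iodo-6-methyl-4-(triisopropylsilyloxy)phenol | Cc1cc(O[Si](C(C)C)(C(C)C)C(C)C)cc(I)c1O | intermediate
4 | (E)-3-methylpent-2-en-4-yn-1-ol | C#C/C(C)=C/CO | starting material
5 | (E)-3-methylpenta-2,4-dien-1-ol | C=C/C(C)=C/CO | intermediate
6 | bis(9-BBN) adduct of 5, boron on C5 and on oxygen, formed in situ | CC(/CCB1C2CCCC1CCC2)=C\COB1C2CCCC1CCC2 | intermediate
7 | 2-[(3E)-5-hydroxy-3-methylpent-3-en-1-yl]-6-methyl-4-(triisopropylsilyloxy)phenol | Cc1cc(O[Si](C(C)C)(C(C)C)C(C)C)cc(CC/C(C)=C/CO)c1O | intermediate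
8 | (2E)-5-[2-hydroxy-3-methyl-5-(triisopropylsilyloxy)phenyl]-3-methylpent-2-en-1-yl methyl carbonate | Cc1cc(O[Si](C(C)C)(C(C)C)C(C)C)cc(CC/C(C)=C/COC(=O)OC)c1O | intermediate
9 | (2S)-2-ethenyl-2,8-dimethyl-6-(triisopropylsilyloxy)chroman | C=C[C@]1(C)CCc2cc(O[Si](C(C)C)(C(C)C)C(C)C)cc(C)c2O1 | intermediate
10 | 9-BBN adduct of 9, boron on the terminal carbon, C2 configuration as in 9, formed in situ | C(C[C@]1(C)CCc2cc(O[Si](C(C)C)(C(C)C)C(C)C)cc(C)c2O1)B1C2CCCC1CCC2 | intermediate
11 | 2-[(2S)-2,8-dimethyl-6-(triisopropylsilyloxy)chroman-2-yl]ethanol | OCC[C@]1(C)CCc2cc(O[Si](C(C)C)(C(C)C)C(C)C)cc(C)c2O1 | intermediate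
12 | (2S)-2-(2-iodoethyl)-2,8-dimethyl-6-(triisopropylsilyloxy)chroman | ICC[C@]1(C)CCc2cc(O[Si](C(C)C)(C(C)C)C(C)C)cc(C)c2O1 | intermediate
13 | (2R)-2,8-dimethyl-2-(pent-3-yn-1-yl)-6-(triisopropylsilyloxy)chroman | CC#CCC[C@]1(C)CCc2cc(O[Si](C(C)C)(C(C)C)C(C)C)cc(C)c2O1 | intermediate
14 | (E)-alkenylzirconocene chloride from 13, Zr on the methyl-bearing carbon, Cp rings drawn σ-bonded, formed in situ | Cl[Zr](/C(C)=C/CC[C@]1(C)CCc2cc(O[Si](C(C)C)(C(C)C)C(C)C)cc(C)c2O1)(C1C=CC=C1)C1C=CC=C1 | intermediate
15 | (2R)-2-[(3E)-4-iodopent-3-en-1-yl]-2,8-dimethyl-6-(triisopropylsilyloxy)chroman | I/C(C)=C/CC[C@]1(C)CCc2cc(O[Si](C(C)C)(C(C)C)C(C)C)cc(C)c2O1 | intermediate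
16 | (4R)-4-benzyl-3-propanoyl-1,3-oxazolidin-2-one | CCC(=O)N1[C@H](Cc2ccccc2)COC1=O | starting material
17 | sodium (Z)-enolate of 16, formed in situ | C/C=C(\[O-])N1[C@H](Cc2ccccc2)COC1=O.[Na+] | intermediate
18 | (4R)-4-benzyl-3-[(2S)-2-methylpent-4-enoyl]-1,3-oxazolidin-2-one | C=CC[C@H](C)C(=O)N1[C@H](Cc2ccccc2)COC1=O | intermediate
19 | (2S)-2-methylpent-4-en-1-ol | C=CC[C@H](C)CO | intermediate
20 | (2S)-2-methylpent-4-enal | C=CC[C@H](C)C=O | intermediate
21 | 2-[(2S)-pent-4-en-2-yl]oxirane, both epimers at the oxirane carbon | C=CC[C@H](C)C1CO1 | intermediate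
22 | (4S)-4,8-dimethylnona-1,7-dien-5-ol, both C5 epimers | C=CC[C@H](C)C(O)CC=C(C)C | intermediate
23 | 9-BBN adduct of 22, boron on C1, hydroxyl as its 9-BBN borinate, formed in situ | CC(C)=CCC(OB1C2CCCC1CCC2)[C@@H](C)CCCB1C2CCCC1CCC2 | intermediate
24 | (2R)-2-[(3E,8S)-9-hydroxy-4,8,12-trimethyltrideca-3,11-dien-1-yl]-2,8-dimethyl-6-(triisopropylsilyloxy)chroman, both C9' epimers | CC(C)=CCC(O)[C@@H](C)CCC/C(C)=C/CC[C@]1(C)CCc2cc(O[Si](C(C)C)(C(C)C)C(C)C)cc(C)c2O1 | intermediate
25 | (2R)-2,8-dimethyl-2-[(3E,8S)-4,8,12-trimethyl-9-oxotrideca-3,11-dien-1-yl]-6-(triisopropylsilyloxy)chroman | CC(C)=CCC(=O)[C@@H](C)CCC/C(C)=C/CC[C@]1(C)CCc2cc(O[Si](C(C)C)(C(C)C)C(C)C)cc(C)c2O1 | intermediate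
26 | (2R)-2,8-dimethyl-2-[(3E,8S)-4,8,12-trimethyl-9-oxotrideca-3,11-dien-1-yl]chroman-6-ol | CC(C)=CCC(=O)[C@@H](C)CCC/C(C)=C/CC[C@]1(C)CCc2cc(O)cc(C)c2O1 | target

**Count and risks**

Total step count: 18.
Longest linear sequence: 12 steps (1, 2, 4, 5, 6, 7, 8, 9, 10, 16, 17, 18).

Steps most likely to fail:

1. Step 6. The allylic etherification may give poor facial selectivity at the fully substituted C2 if the diastereomeric π-allyl complexes do not equilibrate before ring closure. The fallback closes the ring by an enantioselective Wacker-type oxypalladation and sets out from 3. Hydroboration of isoprene with 9-BBN gives 9-(3-methylbut-3-en-1-yl)-9-borabicyclo[3.3.1]nonane F1, which is coupled with 3 (PdCl2(dppf), aq K3PO4) to 2-methyl-6-(3-methylbut-3-en-1-yl)-4-(triisopropylsilyloxy)phenol F2. Treatment with Pd(OCOCF3)2, a Bn-BOXAX bis(oxazoline) ligand of the enantiomer that delivers the (S)-ester, p-benzoquinone, CO and MeOH should close the ring by oxypalladation of the 1,1-disubstituted alkene and trap the alkylpalladium by methoxycarbonylation, giving methyl 2-[(2S)-2,8-dimethyl-6-(triisopropylsilyloxy)chroman-2-yl]acetate F3. Reduction with LiAlH4 comes back to the route at 11.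

2. Step 16. Transmetalation of the hindered, borinate-bearing alkylborane may be slow, so that protodeboronation or β-hydride elimination of the alkylpalladium takes over. The fallback makes the same bond by a Negishi coupling and sets out from 22. TESCl and imidazole give (4S)-4,8-dimethyl-5-(triethylsilyloxy)nona-1,7-diene F4. Hydrozirconation of its terminal alkene with Cp2Zr(H)Cl gives the alkylzirconocene chloride F5, and iodinolysis gives (6S)-9-iodo-2,6-dimethyl-5-(triethylsilyloxy)non-2-ene F6. Zinc insertion (Zn dust, LiCl, THF) gives the alkylzinc iodide F7, which is coupled with 15 under Pd(PPh3)4 to the triethylsilyl ether of 24 F8. PPTS in MeOH removes only the alkyl silyl group and comes back to the route at 24.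

3. Step 14. The basic ylide may enolise the α-methyl aldehyde, eroding the C8' configuration, and material may be lost through volatility. The fallback avoids the aldehyde and sets out from 18. Transamidation with Me(MeO)NH·HCl and AlMe3 gives (2S)-N-methoxy-N,2-dimethylpent-4-enamide F9. Chloromethyllithium (ICH2Cl, MeLi·LiBr, −78 °C) gives (3S)-1-chloro-3-methylhex-5-en-2-one F10. NaBH4 gives (3S)-1-chloro-3-methylhex-5-en-2-ol F11, and K2CO3 in MeOH closes it to the epoxide, coming back to the route at 21.

**Further compounds**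

F1 | step 6 | 9-(3-methylbut-3-en-1-yl)-9-borabicyclo[3.3.1]nonane | C=C(C)CCB1C2CCCC1CCC2
F2 | step 6 | 2-methyl-6-(3-methylbut-3-en-1-yl)-4-(triisopropylsilyloxy)phenol | C=C(C)CCc1cc(O[Si](C(C)C)(C(C)C)C(C)C)cc(C)c1O
F3 | step 6 | methyl 2-[(2S)-2,8-dimethyl-6-(triisopropylsilyloxy)chroman-2-yl]acetate | COC(=O)C[C@]1(C)CCc2cc(O[Si](C(C)C)(C(C)C)C(C)C)cc(C)c2O1
F4 | step 16 | (4S)-4,8-dimethyl-5-(triethylsilyloxy)nona-1,7-diene, both C5 epimers | C=CC[C@H](C)C(O[Si](CC)(CC)CC)CC=C(C)C
F5 | step 16 | alkylzirconocene chloride from F4, Zr on C1, Cp rings drawn σ-bonded | Cl[Zr](CCC[C@H](C)C(O[Si](CC)(CC)CC)CC=C(C)C)(C1C=CC=C1)C1C=CC=C1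
F6 | step 16 | (6S)-9-iodo-2,6-dimethyl-5-(triethylsilyloxy)non-2-ene, both C5 epimers | ICCC[C@H](C)C(O[Si](CC)(CC)CC)CC=C(C)C
F7 | step 16 | alkylzinc iodide from F6 | I[Zn]CCC[C@H](C)C(O[Si](CC)(CC)CC)CC=C(C)C
F8 | step 16 | triethylsilyl ether of 24 | CC(C)=CCC(O[Si](CC)(CC)CC)[C@@H](C)CCC/C(C)=C/CC[C@]1(C)CCc2cc(O[Si](C(C)C)(C(C)C)C(C)C)cc(C)c2O1
F9 | step 14 | (2S)-N-methoxy-N,2-dimethylpent-4-enamide | C=CC[C@H](C)C(=O)N(C)OC
F10 | step 14 | (3S)-1-chloro-3-methylhex-5-en-2-one | C=CC[C@H](C)C(=O)CCl
F11 | step 14 | (3S)-1-chloro-3-methylhex-5-en-2-ol, both C2 epimers | C=CC[C@H](C)C(O)CCl
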